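**Plan**
- Retrosynthesis: the three aryl O–CH3 bonds are cut first (protecting groups), then each pyrone is opened at O1–C2 and C4–C5, giving a core with two malonyl dichloride arms and two molecules of 3-pentanone.
- Enabling feature: in each pyrone, O1–C6(ethyl)=C5(methyl) is the enol of symmetric 3-pentanone, and C2–C3–C4 with the bridge CH2 on C3 is a benzyl-substituted malonyl unit; the two pyrones are identical, so one operation builds both.
- The arms are then cut at the malonate C–CH2 bonds (alkylation), the two aryl–CH2 bonds (chloromethylation) and the aryl–C(O) bond (Friedel–Crafts).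
- Forward: 1,3,5-trimethoxybenzene → aryl ketone → bis(chloromethyl) arene → tetraester → tetra-acid → tetra-acid chloride; both pyrone rings then close in one operation, and demethylation ends the route.
- Stereochemistry: the target has no stereocentre and no stereogenic double bond, so no step has to control configuration.

Key step: step 6

Remark: because the target is achiral, "single enantiomer" is taken to mean the compound itself; it is drawn as the 4-hydroxy-2-pyrone tautomer.

**Step 1**
Reactants: 1 1,3,5-trimethoxybenzene; 2 2-methylpropanoyl chloride (isobutyryl chloride)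
Product: 3 2-methyl-1-(2,4,6-trimethoxyphenyl)propan-1-one
Conditions: AlCl3 (1.1 equiv), CH2Cl2, −10 → 0 °C, 1 h; ice/aq. HCl
Reagents that add atoms: none
Why: Friedel–Crafts acylation of the strongly activated, threefold-symmetric arene should stop after one acylation because the ketone deactivates the ring, and low temperature with short contact time keeps AlCl3 from cleaving the methoxy groups next to the new carbonyl.

**Step 2**
Reactants: 3 2-methyl-1-(2,4,6-trimethoxyphenyl)propan-1-one
Product: 4 1-[3,5-bis(chloromethyl)-2,4,6-trimethoxyphenyl]-2-methylpropan-1-one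
Conditions: (CH2O)n (6 equiv), HCl gas, AcOH, 50 °C
Reagents that add atoms: paraformaldehyde (as formaldehyde), C=O; hydrogen chloride, Cl
Why: Blanc chloromethylation (electrophilic substitution by protonated formaldehyde, then OH→Cl exchange) should occur at both remaining ring positions, each activated by two ortho and one para methoxy group while the twisted ketone deactivates only weakly, and the excess of formaldehyde and HCl keeps the first benzylic chloride from alkylating unreacted arene.

**Step 3**
Reactants: 4 1-[3,5-bis(chloromethyl)-2,4,6-trimethoxyphenyl]-2-methylpropan-1-one; 5 dimethyl malonate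
Product: 6 tetramethyl 2,2'-{[2,4,6-trimethoxy-5-(2-methylpropanoyl)-1,3-phenylene]bis(methylene)}dimalonate
Conditions: 5 (8 equiv), NaH (5 equiv), THF, 0 → 50 °C
Reagents that add atoms: none
Why: Malonic ester alkylation (SN2) of the two electron-rich primary benzylic chlorides by sodium dimethyl malonate should be fast, the large excess of malonate prevents one malonate from being alkylated twice, and the malonate anion is too weak a base to enolise the aryl ketone.

**Step 4**
Reactants: 6 tetramethyl 2,2'-{[2,4,6-trimethoxy-5-(2-methylpropanoyl)-1,3-phenylene]bis(methylene)}dimalonate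
Product: 7 2,2'-{[2,4,6-trimethoxy-5-(2-methylpropanoyl)-1,3-phenylene]bis(methylene)}dimalonic acid
Conditions: KOH (10 equiv), MeOH/H2O 3:1, 50 °C; then 2 M HCl, 0 °C, EtOAc extraction, concentration below 30 °C
Reagents that add atoms: potassium hydroxide, [K+].[OH-]
Why: Saponification of the four unhindered methyl esters is ordinary ester hydrolysis, the hindered aryl ketone and the aryl methyl ethers are inert to hydroxide, and cold acidification without heating keeps the two malonic acid units from decarboxylating.

**Step 5**
Reactants: 7 2,2'-{[2,4,6-trimethoxy-5-(2-methylpropanoyl)-1,3-phenylene]bis(methylene)}dimalonic acid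
Product: 8 2,2'-{[2,4,6-trimethoxy-5-(2-methylpropanoyl)-1,3-phenylene]bis(methylene)}dimalonyl tetrachloride
Conditions: (COCl)2 (8 equiv), DMF (cat.), CH2Cl2, 0 °C → rt; evaporation, toluene chase, used crude at once
Reagents that add atoms: oxalyl chloride, O=C(Cl)C(Cl)=O
Why: Acid chloride formation through the Vilsmeier chloride from oxalyl chloride and catalytic DMF is the standard mild route to monosubstituted malonyl dichlorides; 7 has no free hydroxyl group, its ring has no open position for a Friedel–Crafts closure, and the by-products are volatile, so the crude tetrachloride can be used directly.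

**Step 6**
Reactants: 8 2,2'-{[2,4,6-trimethoxy-5-(2-methylpropanoyl)-1,3-phenylene]bis(methylene)}dimalonyl tetrachloride; 9 3-pentanone
Product: 11 3,3'-{[2,4,6-trimethoxy-5-(2-methylpropanoyl)-1,3-phenylene]bis(methylene)}bis(6-ethyl-4-hydroxy-5-methyl-2H-pyran-2-one), via bis(chlorocarbonyl)ketene 10 (not isolated)
Conditions: 9 (10 equiv), toluene, 100 °C, N2 sweep; extraction into aq. NaHCO3, acidification
Reagents that add atoms: none
Why: Heating expels HCl from each ClCO–CH–COCl unit of 8 to give the (chlorocarbonyl)ketene arms of 10; the enol of 3-pentanone is acylated on oxygen by the acyl chloride (O1–C2, second HCl lost), the enol-ester carbon then adds to the ketene carbon (C4–C5), and tautomerisation gives the 4-hydroxy-2-pyrone. This is the established pyrone synthesis from substituted (chlorocarbonyl)ketenes or malonyl dichlorides and enolisable ketones, run here on two arms of one core. Each ring closes by a six-membered 6-(enolendo)-exo-dig addition of the enol ester to the ketene; the opposite order, C-acylation then 6-exo-trig lactonisation, would give the same ring. No stereocentre is formed. The selectivity needed is capture of each arm by 3-pentanone instead of reaction within the core: the aryl ketone is a hindered, twisted isopropyl ketone, the fully substituted ring cannot undergo Friedel–Crafts closure, the phenols are masked as methyl ethers, and 3-pentanone is in tenfold excess. Because 3-pentanone is symmetric there is no choice between α-carbons, so methyl falls on C5 and ethyl on C6, and the acidic product should separate from neutral by-products by bicarbonate extraction.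

**Step 7**
Reactants: 11 3,3'-{[2,4,6-trimethoxy-5-(2-methylpropanoyl)-1,3-phenylene]bis(methylene)}bis(6-ethyl-4-hydroxy-5-methyl-2H-pyran-2-one)
Product: 12 3,3'-{[2,4,6-trihydroxy-5-(2-methylpropanoyl)-1,3-phenylene]bis(methylene)}bis(6-ethyl-4-hydroxy-5-methyl-2H-pyran-2-one)
Conditions: BBr3 (10 equiv), CH2Cl2, −78 → 0 °C; H2O quench
Reagents that add atoms: none
Why: Boron tribromide ether cleavage (O-coordination, then SN2 attack of bromide on methyl) should remove all three methyl groups, which are di-ortho-substituted and, for the two next to the ketone, chelation-assisted, while the pyrone lactones, the ketone and the CH2 bridges are expected to survive at or below 0 °C and the borates are hydrolysed on aqueous work-up.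

**Compound list**
1 | 1,3,5-trimethoxybenzene | COc1cc(OC)cc(OC)c1 | starting material
2 | 2-methylpropanoyl chloride (isobutyryl chloride) | CC(C)C(=O)Cl | starting material
3 | 2-methyl-1-(2,4,6-trimethoxyphenyl)propan-1-one | CC(C)C(=O)c1c(OC)cc(OC)cc1OC | intermediate
4 | 1-[3,5-bis(chloromethyl)-2,4,6-trimethoxyphenyl]-2-methylpropan-1-one | CC(C)C(=O)c1c(OC)c(CCl)c(OC)c(CCl)c1OC | intermediate
5 | dimethyl malonate | COC(=O)CC(=O)OC | starting material
6 | tetramethyl 2,2'-{[2,4,6-trimethoxy-5-(2-methylpropanoyl)-1,3-phenylene]bis(methylene)}dimalonate | CC(C)C(=O)c1c(OC)c(CC(C(=O)OC)C(=O)OC)c(OC)c(CC(C(=O)OC)C(=O)OC)c1OC | intermediate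
7 | 2,2'-{[2,4,6-trimethoxy-5-(2-methylpropanoyl)-1,3-phenylene]bis(methylene)}dimalonic acid | CC(C)C(=O)c1c(OC)c(CC(C(=O)O)C(=O)O)c(OC)c(CC(C(=O)O)C(=O)O)c1OC | intermediate
8 | 2,2'-{[2,4,6-trimethoxy-5-(2-methylpropanoyl)-1,3-phenylene]bis(methylene)}dimalonyl tetrachloride | CC(C)C(=O)c1c(OC)c(CC(C(Cl)=O)C(Cl)=O)c(OC)c(CC(C(Cl)=O)C(Cl)=O)c1OC | intermediate
9 | 3-pentanone | CCC(=O)CC | starting material
10 | 2,2'-{[2,4,6-trimethoxy-5-(2-methylpropanoyl)-1,3-phenylene]bis(methylene)}bis(3-oxoprop-2-enoyl chloride), the bis(chlorocarbonyl)ketene formed in the flask in step 6 | CC(C)C(=O)c1c(OC)c(CC(=C=O)C(Cl)=O)c(OC)c(CC(=C=O)C(Cl)=O)c1OC | intermediate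
11 | 3,3'-{[2,4,6-trimethoxy-5-(2-methylpropanoyl)-1,3-phenylene]bis(methylene)}bis(6-ethyl-4-hydroxy-5-methyl-2H-pyran-2-one) | CCc1oc(=O)c(Cc2c(OC)c(Cc3c(O)c(C)c(CC)oc3=O)c(OC)c(C(=O)C(C)C)c2OC)c(O)c1C | intermediate
12 | 3,3'-{[2,4,6-trihydroxy-5-(2-methylpropanoyl)-1,3-phenylene]bis(methylene)}bis(6-ethyl-4-hydroxy-5-methyl-2H-pyran-2-one) | CCc1oc(=O)c(Cc2c(O)c(Cc3c(O)c(C)c(CC)oc3=O)c(O)c(C(=O)C(C)C)c2O)c(O)c1C | target

**Total step count:** 7
**Longest linear sequence:** 7 steps (1 → 3 → 4 → 6 → 7 → 8 → 11 → 12)

**Steps most likely to fail**

Step 6. The twofold annulation may stall after one arm, or the ketene arms may be used up by intermolecular oligomerisation or by demethylative lactonisation onto a neighbouring methoxy group before 3-pentanone captures them. The fallback sets out from 4 and comes back at 11, building the pyrone separately and attaching it through the bridge carbons. Methyl 3-oxopentanoate is converted into its dianion (NaH, then n-BuLi, THF, 0 °C) and acylated at C4 with N-methoxy-N-methylpropanamide to give methyl 4-methyl-3,5-dioxoheptanoate F1. This is lactonised with DBU in refluxing toluene to 6-ethyl-4-hydroxy-5-methyl-2H-pyran-2-one F2. A slight excess over two equivalents of F2 is then benzylated at C3 by the bis(chloromethyl) ketone 4 in hexafluoroisopropanol at 40 °C, a Friedel–Crafts-type alkylation through the stabilised 2,6-dimethoxybenzyl cations, which should give 11.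

Step 2. The first benzylic chloride may alkylate unreacted arene (diarylmethane formation), or the reaction may stop after one chloromethylation. The fallback sets out from 1 and comes back at 6, introducing the bridge carbons as aldehydes and the ketone last. Twofold Rieche formylation of 1 (Cl2CHOMe, TiCl4, CH2Cl2) gives 2,4,6-trimethoxybenzene-1,3-dicarbaldehyde F3. Knoevenagel condensation with dimethyl malonate 5 (TiCl4, pyridine, THF) gives tetramethyl 2,2'-[(2,4,6-trimethoxy-1,3-phenylene)dimethanylylidene]dimalonate F4. Hydrogenation (H2, Pd/C, EtOAc) gives tetramethyl 2,2'-[(2,4,6-trimethoxy-1,3-phenylene)bis(methylene)]dimalonate F5. Friedel–Crafts acylation of F5 at its last ring position with 2 (excess AlCl3 to saturate the ester groups, CH2Cl2, 0 °C) then gives 6.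

Step 7. Under the Lewis acid the methylene bridges may scramble (retro-Friedel–Crafts), a freed phenol may cyclodehydrate onto the neighbouring pyrone 4-hydroxyl, or cleavage may stay incomplete. The fallback sets out from 3 and comes back at 12, removing the methyl groups before any bridge exists. Ketone 3 is demethylated with BBr3 (CH2Cl2, −78 °C → rt) to 2-methyl-1-(2,4,6-trihydroxyphenyl)propan-1-one F6. The pyrone 6-ethyl-4-hydroxy-5-methyl-2H-pyran-2-one F2, made as in the fallback to step 6, is aminomethylated with N,N-dimethylmethyleneiminium iodide (CH2Cl2, rt) to the Mannich base 3-[(dimethylamino)methyl]-6-ethyl-4-hydroxy-5-methyl-2H-pyran-2-one F7. Heating F6 with two equivalents of F7 in dioxane should exchange each dimethylamino group for one of the two free ring carbons of F6 by elimination–addition, giving 12 directly.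

**Further compounds**
F1 | step 6 | methyl 4-methyl-3,5-dioxoheptanoate | CCC(=O)C(C)C(=O)CC(=O)OC
F2 | step 6 | 6-ethyl-4-hydroxy-5-methyl-2H-pyran-2-one | CCc1oc(=O)cc(O)c1C
F3 | step 2 | 2,4,6-trimethoxybenzene-1,3-dicarbaldehyde | COc1cc(OC)c(C=O)c(OC)c1C=O
F4 | step 2 | tetramethyl 2,2'-[(2,4,6-trimethoxy-1,3-phenylene)dimethanylylidene]dimalonate | COC(=O)C(=Cc1c(OC)cc(OC)c(C=C(C(=O)OC)C(=O)OC)c1OC)C(=O)OC
F5 | step 2 | tetramethyl 2,2'-[(2,4,6-trimethoxy-1,3-phenylene)bis(methylene)]dimalonate | COC(=O)C(Cc1c(OC)cc(OC)c(CC(C(=O)OC)C(=O)OC)c1OC)C(=O)OC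
F6 | step 7 | 2-methyl-1-(2,4,6-trihydroxyphenyl)propan-1-one | CC(C)C(=O)c1c(O)cc(O)cc1O
F7 | step 7 | 3-[(dimethylamino)methyl]-6-ethyl-4-hydroxy-5-methyl-2H-pyran-2-one | CCc1oc(=O)c(CN(C)C)c(O)c1C
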